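**Assumption:** the target is read as the (2S)-flavanone carrying a cis-(3S,4S)-diol on the dimethylchroman ring. Chroman numbering is used for that ring throughout, and "prenyl" means 3-methylbut-2-en-1-yl.

## Retrosynthetic overview

1. Ring C is closed last: target 15 ⇐ unprotected 2',4',6'-trihydroxychalcone 14 by a catalytic asymmetric 6-endo oxa-Michael addition (the chalcone → flavanone step of flavonoid biosynthesis), which sets C2.
2. 14 ⇐ Claisen–Schmidt condensation of unprotected 2',4',6'-trihydroxyacetophenone 11 with aldehyde 10, whose cis-diol is masked as a cyclic carbonate that the same base removes.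
3. cis-(3S,4S)-Diol ⇐ chromene 6 along the chromene → epoxide → diol path: chemoselective Jacobsen–Katsuki epoxidation (sets C3 and C4), then CO2 insertion with double inversion at C4 (net retention).
4. The pyran ring is closed first: 6 ⇐ symmetrical 4-hydroxy-3,5-diprenylbenzaldehyde 4 by dehydrogenation to an o-quinone methide and oxa-6π electrocyclisation; 4 ⇐ 4-hydroxybenzaldehyde 1 + two equivalents of prenyl bromide 2.
5. Ring order: pyran ring (step 2) → transient oxirane and dioxolanone (steps 3 and 4) → ring C (step 6).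

## Route

**Step 1**
Reactants: 1 4-hydroxybenzaldehyde; 2 prenyl bromide (1-bromo-3-methylbut-2-ene)
Product: 4 4-hydroxy-3,5-bis(3-methylbut-2-en-1-yl)benzaldehyde, via mono-prenyl phenol 3 (not isolated)
Conditions: KOH (10% aq., 3 equiv), 2 (2.5 equiv in total, added in two portions), rt, 48 h
Reagents that add atoms: prenyl bromide (second equivalent, which installs the second prenyl group), CC(C)=CCBr
Why: Two successive ortho-C-alkylations of an ambident phenoxide in water, where hydrogen bonding to the phenoxide oxygen steers the allyl halide to carbon and the blocked para position leaves only the two equivalent ortho sites, so the first equivalent of 2 gives 3 and the second carries it on to 4 (modest yield expected); no stereocentre is formed.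

**Step 2**
Reactants: 4 4-hydroxy-3,5-bis(3-methylbut-2-en-1-yl)benzaldehyde
Product: 6 2,2-dimethyl-8-(3-methylbut-2-en-1-yl)-2H-chromene-6-carbaldehyde, via o-quinone methide 5 (not isolated)
Conditions: DDQ (1.2 equiv), benzene, reflux, 3 h
Reagents that add atoms: none
Why: Biomimetic dehydrogenative cyclisation in which DDQ abstracts hydride from the benzylic, allylic CH2 of one prenyl group and the o-quinone methide 5 closes by oxa-6π electrocyclisation; the single phenolic oxygen is consumed, so the second prenyl group cannot cyclise and the symmetrical 4 is desymmetrised without a selectivity problem; no stereocentre is formed.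

**Step 3**
Reactants: 6 2,2-dimethyl-8-(3-methylbut-2-en-1-yl)-2H-chromene-6-carbaldehyde
Product: 7 (3S,4S)-3,4-epoxy-2,2-dimethyl-8-(3-methylbut-2-en-1-yl)chroman-6-carbaldehyde
Conditions: (S,S)-(salen)MnCl [salen = N,N'-bis(3,5-di-tert-butylsalicylidene)-1,2-cyclohexanediamine dianion] (4 mol %), 4-phenylpyridine N-oxide (0.2 equiv), NaOCl (aq., Na2HPO4 buffer, pH 11.3, 1.5 equiv), CH2Cl2, 0 °C, 4 h
Reagents that add atoms: sodium hypochlorite, [Na+].[O-]Cl
Why: Jacobsen–Katsuki epoxidation, in which the manganese-oxo species oxidises the aryl-conjugated cis-alkene of the 2,2-dimethylchromene much faster than the isolated trisubstituted prenyl alkene, and the (S,S)-ligand delivers oxygen to the face that gives the (3S,4S)-epoxide (the sense known for 6-substituted 2,2-dimethylchromenes and for indene), setting C3 and C4 together.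

**Step 4**
Reactants: 7 (3S,4S)-3,4-epoxy-2,2-dimethyl-8-(3-methylbut-2-en-1-yl)chroman-6-carbaldehyde
Product: 10 (3S,4S)-cis-3,4-(carbonyldioxy)-2,2-dimethyl-8-(3-methylbut-2-en-1-yl)chroman-6-carbaldehyde (cyclic carbonate of the cis-diol), via bromo alkoxide 8 (not isolated), via bromo carbonate 9 (not isolated)
Conditions: CO2 (20 bar), nBu4NBr (0.2 equiv), MeCN, 90 °C, 24 h; recrystallise to raise ee
Reagents that add atoms: carbon dioxide, O=C=O
Why: Halide-catalysed CO2/epoxide cycloaddition in which bromide opens the benzylic C4–O bond with inversion, alkoxide 8 captures CO2 and carbonate 9 displaces bromide with a second inversion, so the C3–O bond is never broken, C4 is retained overall and only the cis-fused (3S,4S)-carbonate forms.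

**Step 5**
Reactants: 10 (3S,4S)-cis-3,4-(carbonyldioxy)-2,2-dimethyl-8-(3-methylbut-2-en-1-yl)chroman-6-carbaldehyde; 11 2',4',6'-trihydroxyacetophenone
Product: 14 (E)-3-[(3S,4S)-3,4-dihydroxy-2,2-dimethyl-8-(3-methylbut-2-en-1-yl)chroman-6-yl]-1-(2,4,6-trihydroxyphenyl)prop-2-en-1-one, via diol aldehyde 12 (not isolated), via aldol adduct 13 (not isolated)
Conditions: 11 (1.2 equiv), KOH (50% aq., 20 equiv), EtOH, Ar, 0 °C to rt, 48 h; then cold aq. citric acid to pH 4, EtOAc, rapid chromatography below 10 °C
Reagents that add atoms: none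
Why: Claisen–Schmidt condensation (aldol addition, then E1cB dehydration to the E-enone) after hydroxide has cleaved the cyclic carbonate at its acyl carbon, which leaves both C–O bonds and the (3S,4S) configuration intact; the polyphenoxide chalcone does not cyclise in strong base, and cold work-up at pH 4 keeps it open.

**Step 6**
Reactants: 14 (E)-3-[(3S,4S)-3,4-dihydroxy-2,2-dimethyl-8-(3-methylbut-2-en-1-yl)chroman-6-yl]-1-(2,4,6-trihydroxyphenyl)prop-2-en-1-one
Product: 15 (2S)-2-[(3S,4S)-3,4-dihydroxy-2,2-dimethyl-8-(3-methylbut-2-en-1-yl)chroman-6-yl]-5,7-dihydroxy-2,3-dihydro-4H-chromen-4-one (CNP0305950.3)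
Conditions: N-[3,5-bis(trifluoromethyl)phenyl]-N'-(6'-methoxycinchonan-9-yl)thiourea (20 mol %) of the pseudo-enantiomeric series (9-epi-quinine or 9-epi-quinidine) that gives (2S)-15, toluene/THF 4:1, −20 °C, 72 h; AcOH quench; preparative HPLC (C18, 0.1% HCO2H)
Reagents that add atoms: none
Why: Proposed new method: a chalcone-isomerase-type 6-endo-trig oxa-Michael addition in which the quinuclidine of the catalyst takes the proton of the free 2'-OH to give a chiral ammonium phenoxide ion pair while the thiourea, together with the chelating 6'-OH, hydrogen-bonds the enone carbonyl, so that the phenoxide adds to one face of Cβ and C2 is set under catalyst control (the remote diol exerts no bias, the 2S:2R ratio is read directly as a diastereomer ratio, and the first run settles the choice of pseudo-enantiomer), the closest known reaction types being the cinchona-alkaloid-catalysed cyclisation of 2',6'-dihydroxychalcones to 5-hydroxyflavanones and bifunctional-thiourea-catalysed intramolecular oxa-Michael additions of activated 2'-hydroxychalcones.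

## Compound list

1 | 4-hydroxybenzaldehyde | O=Cc1ccc(O)cc1 | starting material
2 | prenyl bromide (1-bromo-3-methylbut-2-ene) | CC(C)=CCBr | starting material
3 | 4-hydroxy-3-(3-methylbut-2-en-1-yl)benzaldehyde | CC(C)=CCc1cc(C=O)ccc1O | intermediate (not isolated)
4 | 4-hydroxy-3,5-bis(3-methylbut-2-en-1-yl)benzaldehyde | CC(C)=CCc1cc(C=O)cc(CC=C(C)C)c1O | intermediate
5 | (6Z)-4-formyl-2-(3-methylbut-2-en-1-yl)-6-(3-methylbut-2-en-1-ylidene)cyclohexa-2,4-dien-1-one (o-quinone methide) | CC(C)=CCC1=CC(C=O)=C/C(=C/C=C(C)C)C1=O | intermediate (not isolated)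
6 | 2,2-dimethyl-8-(3-methylbut-2-en-1-yl)-2H-chromene-6-carbaldehyde | CC(C)=CCc1cc(C=O)cc2c1OC(C)(C)C=C2 | intermediate
7 | (3S,4S)-3,4-epoxy-2,2-dimethyl-8-(3-methylbut-2-en-1-yl)chroman-6-carbaldehyde | CC(C)=CCc1cc(C=O)cc2c1OC(C)(C)[C@H]3O[C@@H]23 | intermediate
8 | tetrabutylammonium (3R,4R)-4-bromo-6-formyl-2,2-dimethyl-8-(3-methylbut-2-en-1-yl)chroman-3-olate (trans) | CC(C)=CCc1cc(C=O)cc2c1OC(C)(C)[C@@H]([O-])[C@@H]2Br.CCCC[N+](CCCC)(CCCC)CCCC | intermediate (not isolated)
9 | tetrabutylammonium (3R,4R)-4-bromo-6-formyl-2,2-dimethyl-8-(3-methylbut-2-en-1-yl)chroman-3-yl carbonate (trans) | CC(C)=CCc1cc(C=O)cc2c1OC(C)(C)[C@@H](OC([O-])=O)[C@@H]2Br.CCCC[N+](CCCC)(CCCC)CCCC | intermediate (not isolated)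
10 | (3S,4S)-cis-3,4-(carbonyldioxy)-2,2-dimethyl-8-(3-methylbut-2-en-1-yl)chroman-6-carbaldehyde | CC(C)=CCc1cc(C=O)cc2c1OC(C)(C)[C@H]3OC(=O)O[C@@H]23 | intermediate
11 | 2',4',6'-trihydroxyacetophenone | CC(=O)c1c(O)cc(O)cc1O | starting material
12 | (3S,4S)-3,4-dihydroxy-2,2-dimethyl-8-(3-methylbut-2-en-1-yl)chroman-6-carbaldehyde | CC(C)=CCc1cc(C=O)cc2c1OC(C)(C)[C@@H](O)[C@H]2O | intermediate (not isolated)
13 | 3-[(3S,4S)-3,4-dihydroxy-2,2-dimethyl-8-(3-methylbut-2-en-1-yl)chroman-6-yl]-3-hydroxy-1-(2,4,6-trihydroxyphenyl)propan-1-one (both carbinol epimers) | CC(C)=CCc1cc(C(O)CC(=O)c2c(O)cc(O)cc2O)cc2c1OC(C)(C)[C@@H](O)[C@H]2O | intermediate (not isolated)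
14 | (E)-3-[(3S,4S)-3,4-dihydroxy-2,2-dimethyl-8-(3-methylbut-2-en-1-yl)chroman-6-yl]-1-(2,4,6-trihydroxyphenyl)prop-2-en-1-one | CC(C)=CCc1cc(/C=C/C(=O)c2c(O)cc(O)cc2O)cc2c1OC(C)(C)[C@@H](O)[C@H]2O | intermediate
15 | (2S)-2-[(3S,4S)-3,4-dihydroxy-2,2-dimethyl-8-(3-methylbut-2-en-1-yl)chroman-6-yl]-5,7-dihydroxy-2,3-dihydro-4H-chromen-4-one | CC(C)=CCc1cc([C@@H]2CC(=O)c3c(O)cc(O)cc3O2)cc2c1OC(C)(C)[C@@H](O)[C@H]2O | target

## Step count and risks

Total steps: 6. Longest linear sequence: 6 (1 → 4 → 6 → 7 → 10 → 14 → 15); 2 and 11 are used as purchased.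

**Highest risk: the asymmetric cyclisation (step 6).** The catalyst may give a low diastereomer ratio, and background cyclisation of the free chalcone is unselective. The fallback sets out from 14 and gives up catalyst control. NaOAc in EtOH at 40 °C closes ring C without selectivity to a 1:1 mixture of 15 and its C2 epimer, (2R)-2-[(3S,4S)-3,4-dihydroxy-2,2-dimethyl-8-(3-methylbut-2-en-1-yl)chroman-6-yl]-5,7-dihydroxy-2,3-dihydro-4H-chromen-4-one F5. Because the diol is enantiopure, the two are diastereomers and can be separated on an achiral preparative column under acidic eluent. F5 is reopened to 14 with cold aqueous KOH, re-acidified and cycled again, so the material converges on 15.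

**Second: the unprotected Claisen–Schmidt condensation (step 5).** The polyanion of 11 may condense sluggishly, and the free chalcone may cyclise during isolation. The fallback sets out from 11 and masks the two non-chelated phenols. Allyl bromide (2.2 equiv) and K2CO3 in refluxing acetone give 1-[2-hydroxy-4,6-bis(prop-2-en-1-yloxy)phenyl]ethan-1-one F3. Condensation of F3 with 10 under KOH/EtOH (the carbonate is again cleaved in the flask) gives (E)-3-[(3S,4S)-3,4-dihydroxy-2,2-dimethyl-8-(3-methylbut-2-en-1-yl)chroman-6-yl]-1-[2-hydroxy-4,6-bis(prop-2-en-1-yloxy)phenyl]prop-2-en-1-one F4. Pd(PPh3)4 (5 mol %, zerovalent palladium) with K2CO3 in MeOH at rt then transfers both allyl groups to methanol. These conditions spare the prenyl alkene and the acid-sensitive benzylic diol and hold the product as its phenoxide. Cold acidification to pH 4 comes back to the route at 14.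

**Third: the CO2 insertion (step 4).** The epoxide is internal and flanked by a quaternary carbon, so it may react slowly or rearrange to a chromanone on heating. The fallback sets out from 7 and builds the same carbonate stepwise by neighbouring-group participation. LiBr/AcOH in THF at 0 °C opens C4 with inversion to the trans-bromohydrin (3R,4R)-4-bromo-3-hydroxy-2,2-dimethyl-8-(3-methylbut-2-en-1-yl)chroman-6-carbaldehyde F1. Boc2O with catalytic DMAP in MeCN then gives (3R,4R)-4-bromo-6-formyl-2,2-dimethyl-8-(3-methylbut-2-en-1-yl)chroman-3-yl tert-butyl carbonate F2. Warming F2 in MeCN at 70 °C over NaHCO3 lets the Boc carbonyl oxygen displace bromide from the rear with loss of 2-methylpropene. This comes back to the route at 10 with the same net retention at C4.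

## Further compounds

F1 | step 4 | (3R,4R)-4-bromo-3-hydroxy-2,2-dimethyl-8-(3-methylbut-2-en-1-yl)chroman-6-carbaldehyde | CC(C)=CCc1cc(C=O)cc2c1OC(C)(C)[C@@H](O)[C@@H]2Br
F2 | step 4 | (3R,4R)-4-bromo-6-formyl-2,2-dimethyl-8-(3-methylbut-2-en-1-yl)chroman-3-yl tert-butyl carbonate | CC(C)=CCc1cc(C=O)cc2c1OC(C)(C)[C@@H](OC(=O)OC(C)(C)C)[C@@H]2Br
F3 | step 5 | 1-[2-hydroxy-4,6-bis(prop-2-en-1-yloxy)phenyl]ethan-1-one | CC(=O)c1c(O)cc(OCC=C)cc1OCC=C
F4 | step 5 | (E)-3-[(3S,4S)-3,4-dihydroxy-2,2-dimethyl-8-(3-methylbut-2-en-1-yl)chroman-6-yl]-1-[2-hydroxy-4,6-bis(prop-2-en-1-yloxy)phenyl]prop-2-en-1-one | CC(C)=CCc1cc(/C=C/C(=O)c2c(O)cc(OCC=C)cc2OCC=C)cc2c1OC(C)(C)[C@@H](O)[C@H]2O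
F5 | step 6 | (2R)-2-[(3S,4S)-3,4-dihydroxy-2,2-dimethyl-8-(3-methylbut-2-en-1-yl)chroman-6-yl]-5,7-dihydroxy-2,3-dihydro-4H-chromen-4-one | CC(C)=CCc1cc([C@H]2CC(=O)c3c(O)cc(O)cc3O2)cc2c1OC(C)(C)[C@@H](O)[C@H]2O
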